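If both products form on the same free catalyst and reagent, their rates per unit of substrate keep one ratio whatever happens to those two, and this selectivity factor is taken as the same in the dawn run, the noon run and the flask.

the same everywhere: left-handed substrate 17 mM; right-handed substrate 17 mM; racemization catalyst 0.61 mM; impurity 66 µM
- dawn: reagent 51 mM; free catalyst 0.48 mM; run made earlier
- noon: reagent 51 mM; free catalyst 0.75 mM; run made earlier
- flask: reagent 51.0 mM; free catalyst 0.34 mM; time 12 min

| run | time / min | left-handed product / % | right-handed product / % | left-handed substrate / % |
|---|---|---|---|---|
| dawn | 1.33 | 39 | 19 | 18 |
| dawn | 2.50 | 46 | 22 | 14 |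
| dawn | 4.00 | 51 | 28 | 10 |
| dawn | 5.00 | 54 | 26 | 7 |
| dawn | 6.00 | 54 | 27 | 11 |
| dawn | 8.00 | 56 | 30 | 3 |
| noon | 0.500 | 29 | 14 | 25 |
| noon | 1.33 | 44 | 23 | 12 |
| noon | 2.50 | 51 | 33 | 3 |
| noon | 4.00 | 54 | 33 | 5 |
| noon | 6.00 | 59 | 35 | 1 |
| noon | 8.00 | 58 | 33 | 5 |

(standard deviation of a reading: 2 percentage points)

- free catalyst is single-handed; left-handed substrate and right-handed substrate are mirror images of each other, charged as a racemate, each of them at the stated concentration
- an excess is the difference of the two amounts in percent of their sum
- an excess is below zero if the other one leads

* left-handed product and right-handed product together, in percent of the left-handed substrate and right-handed substrate charged together, at 12 min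
* excess of left-handed product over right-handed product in the product at 12 min
* whether the exchange between left-handed substrate and right-handed substrate keeps pace with the reaction: how far the product's excess at 12 min gets from its value without exchange to its value with instant exchange (above 80 % keeps pace, below 20 % hardly takes part, else lags behind)

The noon reading at 0.500 min is the earliest, so exchange has had the least time there. Treating each substrate as used up on its own, its 29 % of left-handed product and 14 % of right-handed product give a selectivity factor of 2.64, a reading with the scatter of the readings. Product formed while the two substrates stand equal then carries the equal-substrate excess, (factor − 1)/(factor + 1), of 45.1 %. The dawn run reads an excess of 30.2 % at 8.00 min. The flask holds less free catalyst (0.34 mM against 0.48 mM), so the reckoning here places its excess between these two values.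

The forecast gives 71 %, 35 % and "lags behind", holding that “the reaction has nearly stopped by 12 min”.

The flask gives 82.8 %, 34.7 % and "lags behind", at 65 % of the way. The excess agrees with the forecast, but the yield stands 12 percentage points above it, with 13.7 % of the catalyst charge still free at 12.0 min.

    reagent + free catalyst + right-handed substrate → free catalyst + right-handed product (k = 430 M⁻² s⁻¹)
    left-handed substrate + racemization catalyst ⇌ right-handed substrate + racemization catalyst, rate k2*[racemization catalyst]*[left-handed substrate] forward; the back reaction follows from the equilibrium constant (k = 9.90 M⁻¹ s⁻¹)
    reagent + free catalyst + left-handed substrate → free catalyst + left-handed product (k = 1100 M⁻² s⁻¹)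
    free catalyst + impurity → spent catalyst (k = 3.00 × 10⁵ M⁻¹ s⁻¹)
    free catalyst ⇌ dormant form (K = 6.30, k = 0.00390 s⁻¹)

At 12.0 min the flask's exchange relaxes, both ways together, with a half-life of 0.956 min, against 9.9 min for left-handed substrate by its own step, ten times longer. The flask's left-handed and right-handed substrate stand at 24.6 % and 33.6 % at 1.20 min, then at 8.29 % and 8.87 % at 12.0 min, and its excess at that time stands 10 points under the equal-substrate excess read from the noon run. The neighbour charged with 0.085 mM of free catalyst reaches 17.7 % with an excess of 42.9 %, 2.2 points under the same value.

All runs were generated by integration for substances that don't exist, and the scatter is random.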